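**Plan**
1. The retrosynthesis cuts, in both pyranone rings at once, the ketone–aryl bonds (C4–C4a, C4''–C4a'') and the ring-ether bonds (O1–C2, O1''–C2''). What remains is two molecules of phloroglucinol and one achiral diacid, 2-(4-hydroxybenzylidene)-3-(4-methoxybenzylidene)succinic acid, whose central C–C bond is the C3–C3'' bond of the target.
2. The enabling feature: C4(=O)–C3–C3''–C4''(=O) is a succinate 1,4-dicarbonyl array with an α-branched cinnamoyl unit on each side, and ring A and its twin are threefold-symmetric phloroglucinol. Every ring carbon is therefore a C-acylation site flanked by two OH groups, so there is no regiochemical choice, an ortho OH is always at hand for closure, and ring A needs no protecting group.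
3. Forward: the chain is built first (two successive Stobbe condensations put the two different arylidene groups on dimethyl succinate), the ester and silyl ether are hydrolysed, and both C rings then arise together in one acylation/oxa-Michael operation.
4. Stereochemistry: no stereocentre exists before the key step. 2,3-trans in each ring comes from thermodynamic control (reversible ring closure, enolisable C3); the like pairing of the two halves comes from separation with recycling of the unlike isomer; the absolute configuration comes from resolution on a chiral stationary phase as the last operation.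

Key step: step 5

Remark on the chemistry: unprimed locants denote the flavanone half that carries the 4-methoxyphenyl group and double-primed locants the half that carries the 4-hydroxyphenyl group (4' and 4''' are the para positions of these aryl groups). All four stereocentres of this 5-hydroxyflavanone system are labile to base (C3 by enolisation, C2 by ring opening), so they are set last and the resolved product is kept in neutral or slightly acidic media.

**Step 1**
Reactants: 1 dimethyl succinate; 2 4-methoxybenzaldehyde
Product: 3 (E)-4-(4-methoxyphenyl)-3-(methoxycarbonyl)but-3-enoic acid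
Conditions: NaOMe, MeOH, reflux; then aq. HCl
Reagents that add atoms: none
Why: Stobbe condensation, in which aldol addition is followed by irreversible transfer of one ester group into the carboxylate, so the reaction should stop at the half-ester with the usual E alkene (aryl trans to CO2Me); no stereocentre is formed.

**Step 2**
Reactants: 3 (E)-4-(4-methoxyphenyl)-3-(methoxycarbonyl)but-3-enoic acid
Product: 4 dimethyl (E)-2-(4-methoxybenzylidene)butanedioate
Conditions: MeOH, H2SO4 (cat.), reflux
Reagents that add atoms: methanol, CO
Why: Fischer esterification of the unhindered aliphatic CO2H restores a diester with one acidic CH2 for the second condensation and should leave the conjugated ester and the alkene geometry untouched.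

**Step 3**
Reactants: 4 dimethyl (E)-2-(4-methoxybenzylidene)butanedioate; 5 4-(tert-butyldimethylsilyloxy)benzaldehyde
Product: 6 (2E,3E)-2-(4-methoxybenzylidene)-3-[4-(tert-butyldimethylsilyloxy)benzylidene]butanedioic acid 4-methyl ester (free CO2H on the carbon that bears the 4-methoxybenzylidene group)
Conditions: LiN(iPr)2 (1.1 equiv), THF, −78 °C to rt; then cold dilute aq. HCl
Reagents that add atoms: none
Why: second Stobbe condensation at the only remaining CH2, a standard entry to unsymmetrical bis(arylidene)succinates; the ester of the first arm is the one converted into the carboxylate, the silyl ether should survive the non-nucleophilic base, and the alkene geometry (E,E expected) is of no consequence later.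

**Step 4**
Reactants: 6 (2E,3E)-2-(4-methoxybenzylidene)-3-[4-(tert-butyldimethylsilyloxy)benzylidene]butanedioic acid 4-methyl ester
Product: 7 (2E,3E)-2-(4-hydroxybenzylidene)-3-(4-methoxybenzylidene)butanedioic acid
Conditions: KOH (excess), MeOH/H2O, reflux; then aq. HCl to pH 2, 0 °C
Reagents that add atoms: potassium hydroxide, [K+].[OH-]
Why: saponification of the remaining conjugated methyl ester; the aryl silyl ether is cleaved by hydroxide in the same pot because phenoxide is a good leaving group on silicon, and the aryl methyl ether is inert.

**Step 5**
Reactants: 7 (2E,3E)-2-(4-hydroxybenzylidene)-3-(4-methoxybenzylidene)butanedioic acid; 8 phloroglucinol (3 equiv)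
Product: 10 racemic (2S*,3R*,2''S*,3''R*)-5,7,5'',7'',4'''-pentahydroxy-4'-methoxy-3,3''-biflavanone, via bis-chalcone 9 (not isolated)
Conditions: BF3·OEt2 (neat, excess), 80 °C; then NaOAc, MeOH/H2O, 60 °C; chromatography (silica, then Sephadex LH-20)
Reagents that add atoms: none
Why: BF3 converts each CO2H of 7 into an acyloxyboron mixed anhydride that acylates phloroglucinol at carbon (Friedel–Crafts acylation, directly or by O-acylation and Fries shift); each 2',4',6'-trihydroxychalcone unit of 9 is held as an O–BF2 chelate through one ortho OH while the other ortho OH adds to the benzylidene carbon (oxa-Michael) and the enol is protonated at C3, and the same sequence in the second arm closes the twin ring in the same flask. The closest known reaction type is the one-pot BF3·OEt2- or strong-acid-mediated acylation of phloroglucinol with carboxylic acids (the deoxybenzoin stage of isoflavone syntheses, which tolerates 4-hydroxy- and 4-methoxyphenyl groups) and its extension with α,β-unsaturated acids or acid chlorides to 5,7-dihydroxychroman-4-ones and flavanones. Each pyranone ring closes in the 6-endo-trig mode. C2, C3, C2'' and C3'' arise under thermodynamic control: the oxa-Michael step is reversible and C3 is enolisable, so the NaOAc stage should settle each ring in the 2,3-trans diequatorial form, whereas the like or unlike pairing of the two halves is not controlled, so the like racemate 10 is taken by chromatography and the unlike isomer is returned to the NaOAc equilibration. The step needs C-acylation to outrun conjugate C-alkylation at the benzylidene carbon (4-aryl-dihydrocoumarin formation), which the chelate-stabilised ketone sink and the α-branched, twisted diene of 7 should favour, and it needs no positional control on the phenol because the three ring carbons of phloroglucinol are equivalent and each is flanked by two OH groups. Either alkene geometry of 7 leads to the same product.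

**Step 6**
Reactants: 10 racemic (2S*,3R*,2''S*,3''R*)-5,7,5'',7'',4'''-pentahydroxy-4'-methoxy-3,3''-biflavanone
Product: 11 (2S,3R,2''S,3''R)-5,7,5'',7'',4'''-pentahydroxy-4'-methoxy-3,3''-biflavanone (CNP0196568.1)
Conditions: preparative HPLC, amylose tris(3,5-dimethylphenylcarbamate) on silica, n-hexane/iPrOH/0.1% HCO2H, rt
Reagents that add atoms: none
Why: chromatographic resolution of enantiomers on a chiral stationary phase separates 11 from its mirror image without reagent or base, so the stereocentres fixed relatively in step 5 are not disturbed; the configuration would be assigned from the ECD Cotton effects of the flavanone chromophore, and the unwanted enantiomer can be re-equilibrated with NaOAc and recycled.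

**Compound list**
1 | dimethyl succinate | COC(=O)CCC(=O)OC | starting material
2 | 4-methoxybenzaldehyde | COc1ccc(C=O)cc1 | starting material
3 | (E)-4-(4-methoxyphenyl)-3-(methoxycarbonyl)but-3-enoic acid | COC(=O)/C(=C/c1ccc(OC)cc1)CC(=O)O | intermediate
4 | dimethyl (E)-2-(4-methoxybenzylidene)butanedioate | COC(=O)/C(=C/c1ccc(OC)cc1)CC(=O)OC | intermediate
5 | 4-(tert-butyldimethylsilyloxy)benzaldehyde | CC(C)(C)[Si](C)(C)Oc1ccc(C=O)cc1 | starting material
6 | (2E,3E)-2-(4-methoxybenzylidene)-3-[4-(tert-butyldimethylsilyloxy)benzylidene]butanedioic acid 4-methyl ester | COC(=O)/C(=C/c1ccc(O[Si](C)(C)C(C)(C)C)cc1)/C(=C\c1ccc(OC)cc1)C(=O)O | intermediate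
7 | (2E,3E)-2-(4-hydroxybenzylidene)-3-(4-methoxybenzylidene)butanedioic acid | OC(=O)/C(=C/c1ccc(O)cc1)/C(=C\c1ccc(OC)cc1)C(=O)O | intermediate
8 | phloroglucinol (benzene-1,3,5-triol) | Oc1cc(O)cc(O)c1 | starting material
9 | (2E,3E)-2-(4-hydroxybenzylidene)-3-(4-methoxybenzylidene)-1,4-bis(2,4,6-trihydroxyphenyl)butane-1,4-dione (bis-chalcone, formed as its boron chelate) | O=C(c1c(O)cc(O)cc1O)/C(=C/c1ccc(O)cc1)/C(=C\c1ccc(OC)cc1)C(=O)c1c(O)cc(O)cc1O | intermediate
10 | racemic (2S*,3R*,2''S*,3''R*)-5,7,5'',7'',4'''-pentahydroxy-4'-methoxy-3,3''-biflavanone (both rings 2,3-trans, like pairing; 1:1 mixture of the two enantiomers) | COc1ccc([C@H]2Oc3cc(O)cc(O)c3C(=O)[C@@H]2[C@H]2C(=O)c3c(O)cc(O)cc3O[C@@H]2c2ccc(O)cc2)cc1.COc1ccc([C@@H]2Oc3cc(O)cc(O)c3C(=O)[C@H]2[C@@H]2C(=O)c3c(O)cc(O)cc3O[C@H]2c2ccc(O)cc2)cc1 | intermediate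
11 | (2S,3R,2''S,3''R)-5,7,5'',7'',4'''-pentahydroxy-4'-methoxy-3,3''-biflavanone | COc1ccc([C@H]2Oc3cc(O)cc(O)c3C(=O)[C@@H]2[C@H]2C(=O)c3c(O)cc(O)cc3O[C@@H]2c2ccc(O)cc2)cc1 | target

**Total step count:** 6
**Longest linear sequence:** 6 steps (1 → 3 → 4 → 6 → 7 → 10 → 11)

**Steps most likely to fail**

Step 5. The risk is conjugate C-alkylation of phloroglucinol at the electron-rich benzylidene carbons running ahead of C-acylation, which would lead to lactone (4-aryl-dihydrocoumarin) skeletons; acid-promoted dehydration of the 1,4-diketone is a lesser concern. The fallback sets out from 7 and 8 and returns at 9. Compound 7 would be converted with MeNHOMe·HCl, EDC·HCl and iPr2NEt into the bis(N-methoxy-N-methylamide) F1. Compound 8 would be protected with MOMCl and NaH as 1,3,5-tris(methoxymethoxy)benzene F2, which would be lithiated with n-BuLi (THF, 0 °C) and added in excess to F1 (Weinreb ketone synthesis; the first equivalent only deprotonates the phenol, and the aryl-lithium can attack nothing but the amide carbonyl) to give the hexakis(methoxymethyl)-protected bis-chalcone F3. HCl in MeOH would remove the six acetal groups to give 9, which closes to 10 under the NaOAc stage of step 5.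

Step 3. The risk is incomplete condensation of the hindered dienolate, retro-aldol cleavage and self-condensation of 4. The fallback sets out from 4 and returns at 7. Wohl–Ziegler bromination of the allylic, ester-activated CH2 (NBS, AIBN, PhCF3, 80 °C) would give dimethyl 2-bromo-3-(4-methoxybenzylidene)butanedioate F4, and Michaelis–Arbuzov reaction with P(OMe)3 (110 °C) the phosphonate F5. Horner–Wadsworth–Emmons olefination of F5 with 5 (NaH, THF, 0 °C to rt) would give dimethyl (2E,3E)-2-(4-methoxybenzylidene)-3-[4-(tert-butyldimethylsilyloxy)benzylidene]butanedioate F6, which under the conditions of step 4 gives 7.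

Step 6. The risk is erosion of configurational purity by epimerisation at C2 or C3 in solution during collection and evaporation, or incomplete separation from traces of the unlike diastereomer. The fallback sets out from 10 and returns at 11. It is a kinetic resolution by Noyori-type asymmetric transfer hydrogenation with RuCl(p-cymene)[TsDPEN] (catalyst enantiomer chosen to leave 11 unreduced) in HCO2H/Et3N (5:2) and EtOAc at rt. By analogy with simple flavanones, the (2R,3S,2''R,3''S) enantiomer should then be reduced faster, to the all-equatorial bis(flavan-4-ol) F7 (both C4 carbonyls reduced, each 4-OH cis to the 2-aryl group and trans to the 3-substituent), while 11 should remain and be separated by ordinary chromatography.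

**Further compounds**
F1 | step 5 | (2E,3E)-2-(4-hydroxybenzylidene)-3-(4-methoxybenzylidene)-N,N'-dimethoxy-N,N'-dimethylbutanediamide | CON(C)C(=O)/C(=C/c1ccc(O)cc1)/C(=C\c1ccc(OC)cc1)C(=O)N(C)OC
F2 | step 5 | 1,3,5-tris(methoxymethoxy)benzene | COCOc1cc(OCOC)cc(OCOC)c1
F3 | step 5 | (2E,3E)-2-(4-hydroxybenzylidene)-3-(4-methoxybenzylidene)-1,4-bis[2,4,6-tris(methoxymethoxy)phenyl]butane-1,4-dione | O=C(c1c(OCOC)cc(OCOC)cc1OCOC)/C(=C/c1ccc(O)cc1)/C(=C\c1ccc(OC)cc1)C(=O)c1c(OCOC)cc(OCOC)cc1OCOC
F4 | step 3 | dimethyl 2-bromo-3-[(Z)-4-methoxybenzylidene]butanedioate (racemic at C2) | COC(=O)C(Br)/C(=C\c1ccc(OC)cc1)C(=O)OC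
F5 | step 3 | dimethyl 2-(dimethoxyphosphoryl)-3-[(Z)-4-methoxybenzylidene]butanedioate (racemic at C2) | COC(=O)C(P(=O)(OC)OC)/C(=C\c1ccc(OC)cc1)C(=O)OC
F6 | step 3 | dimethyl (2E,3E)-2-(4-methoxybenzylidene)-3-[4-(tert-butyldimethylsilyloxy)benzylidene]butanedioate | COC(=O)/C(=C/c1ccc(O[Si](C)(C)C(C)(C)C)cc1)/C(=C\c1ccc(OC)cc1)C(=O)OC
F7 | step 6 | bis(flavan-4-ol) from the (2R,3S,2''R,3''S) enantiomer of 11, both C4 carbonyls reduced, 4-OH cis to 2-aryl and trans to the 3-substituent in each ring | COc1ccc([C@@H]2Oc3cc(O)cc(O)c3[C@H](O)[C@H]2[C@@H]2[C@@H](O)c3c(O)cc(O)cc3O[C@H]2c2ccc(O)cc2)cc1
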